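**Retrosynthetic overview**

- Target 21 is the tris-MOM ether 20 after acetal cleavage. Ring C of 20 is closed last by forming C3–C4 in an asymmetric intramolecular alkene hydroacylation of the achiral aldehyde 19 (formyl carbon = C4, enol ether alkene = C2=C3).
- Enabling feature: C2 carries both the ring oxygen O1 and the ring B aryl group. One oxidation level up it is therefore the inner carbon of a 1-arylvinyl aryl ether whose terminal carbon C3 has no allylic hydrogen and can reach the formyl carbon on ring A, ortho to O1, only in the six-ring sense. Hydride delivery to C2 creates the only stereocentre.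
- The enol ether of 19 comes from methylenation of aryl benzoate 16. Its O1–C2 bond is made by esterification of ring A phenol 7 with ring B acid 13; the formyl carbon is carried through as a silyl-protected hydroxymethyl group.
- Both prenyl groups come from two aromatic Claisen rearrangements (allyl ethers from 2,4,6-trihydroxybenzaldehyde and methyl isovanillate) and one double cross-metathesis. The ring A Claisen step also frees the phenol that becomes O1.
- Ring order: rings A and B are bought; ring C is the only ring formed (step 15).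

Key step: step 15

Assumption: the sense of induction of the bisphosphine in step 15 cannot be predicted with certainty; the route is written for the DTBM-SEGPHOS enantiomer that gives (2S)-20, which a trial on 19 would identify.

**Route**

Step 1
Reactants: 1 2,4,6-trihydroxybenzaldehyde
Product: 2 2-hydroxy-4,6-bis(methoxymethoxy)benzaldehyde
Conditions: MOMCl (2.2 equiv), i-Pr2NEt, CH2Cl2, 0 °C to rt
Reagents that add atoms: chloromethyl methyl ether, COCCl
Why: Williamson-type O-alkylation should take the para phenol and one ortho phenol, while the last ortho phenol stays free because it is held in the hydrogen bond to the formyl oxygen.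

Step 2
Reactants: 2 2-hydroxy-4,6-bis(methoxymethoxy)benzaldehyde
Product: 3 2-(allyloxy)-4,6-bis(methoxymethoxy)benzaldehyde
Conditions: allyl bromide, K2CO3, DMF, 50 °C
Reagents that add atoms: allyl bromide, C=CCBr
Why: Williamson etherification in DMF breaks the chelate and puts the allyl group on the oxygen that will become O1.

Step 3
Reactants: 3 2-(allyloxy)-4,6-bis(methoxymethoxy)benzaldehyde
Product: 4 [2-(allyloxy)-4,6-bis(methoxymethoxy)phenyl]methanol
Conditions: NaBH4, MeOH/THF, 0 °C
Reagents that add atoms: none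
Why: Chemoselective hydride reduction lowers the formyl carbon to the alcohol level so that it can be masked before the titanium methylenation of step 12, which would otherwise attack it.

Step 4
Reactants: 4 [2-(allyloxy)-4,6-bis(methoxymethoxy)phenyl]methanol
Product: 5 tert-butyl{[2-(allyloxy)-4,6-bis(methoxymethoxy)phenyl]methoxy}dimethylsilane
Conditions: TBSCl, imidazole, DMF, rt
Reagents that add atoms: tert-butyldimethylsilyl chloride, CC(C)(C)[Si](C)(C)Cl
Why: Standard silylation of a primary alcohol gives a heat- and base-stable ether that is orthogonal to the MOM ethers.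

Step 5
Reactants: 5 tert-butyl{[2-(allyloxy)-4,6-bis(methoxymethoxy)phenyl]methoxy}dimethylsilane
Product: 7 2-allyl-6-{[(tert-butyldimethylsilyl)oxy]methyl}-3,5-bis(methoxymethoxy)phenol, via ortho-dienone 6 (not isolated)
Conditions: PhNEt2, 190 °C, sealed tube
Reagents that add atoms: none
Why: Aromatic Claisen rearrangement; the [3,3] shift can end productively only at the single unsubstituted ortho carbon, and tautomerisation of the dienone returns the free phenol on the oxygen that becomes O1, with the allyl group at the future C8.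

Step 6
Reactants: 8 methyl 3-hydroxy-4-methoxybenzoate
Product: 9 methyl 3-(allyloxy)-4-methoxybenzoate
Conditions: allyl bromide, K2CO3, acetone, reflux
Reagents that add atoms: allyl bromide, C=CCBr
Why: Williamson etherification of the only phenol.

Step 7
Reactants: 9 methyl 3-(allyloxy)-4-methoxybenzoate
Product: 11 methyl 2-allyl-3-hydroxy-4-methoxybenzoate, via ortho-dienone 10 (not isolated)
Conditions: PhNEt2, 200 °C, sealed tube
Reagents that add atoms: none
Why: Aromatic Claisen rearrangement; the other ortho carbon carries the methoxy group, so the allyl group should arrive at C2, between the phenol and the ester, which is the substitution pattern of ring B.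

Step 8
Reactants: 11 methyl 2-allyl-3-hydroxy-4-methoxybenzoate
Product: 12 methyl 2-allyl-4-methoxy-3-(methoxymethoxy)benzoate
Conditions: MOMCl, i-Pr2NEt, CH2Cl2, 0 °C to rt
Reagents that add atoms: chloromethyl methyl ether, COCCl
Why: O-alkylation gives the same acetal protecting group as on ring A, so that one final step frees all three phenols.

Step 9
Reactants: 12 methyl 2-allyl-4-methoxy-3-(methoxymethoxy)benzoate
Product: 13 2-allyl-4-methoxy-3-(methoxymethoxy)benzoic acid
Conditions: LiOH, THF/MeOH/H2O, 50 °C; then dilute HCl to pH 4, 0 °C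
Reagents that add atoms: lithium hydroxide, [Li+].[OH-]
Why: Saponification of a methyl benzoate; the brief cold acidification to pH 4 should leave the MOM ether intact.

Step 10
Reactants: 7 2-allyl-6-{[(tert-butyldimethylsilyl)oxy]methyl}-3,5-bis(methoxymethoxy)phenol; 13 2-allyl-4-methoxy-3-(methoxymethoxy)benzoic acid
Product: 15 2-allyl-6-{[(tert-butyldimethylsilyl)oxy]methyl}-3,5-bis(methoxymethoxy)phenyl 2-allyl-4-methoxy-3-(methoxymethoxy)benzoate, via O-acylisourea 14 (not isolated)
Conditions: DCC, DMAP (0.3 equiv), CH2Cl2, rt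
Reagents that add atoms: none
Why: Steglich esterification; carbodiimide activation and DMAP acyl transfer form the aryl ester, which is the O1–C2 bond of the target at the ester oxidation level.

Step 11
Reactants: 15 2-allyl-6-{[(tert-butyldimethylsilyl)oxy]methyl}-3,5-bis(methoxymethoxy)phenyl 2-allyl-4-methoxy-3-(methoxymethoxy)benzoate
Product: 16 2-{[(tert-butyldimethylsilyl)oxy]methyl}-3,5-bis(methoxymethoxy)-6-(3-methylbut-2-enyl)phenyl 4-methoxy-3-(methoxymethoxy)-2-(3-methylbut-2-enyl)benzoate
Conditions: 2-methyl-2-butene (large excess), second-generation Grubbs catalyst RuCl2(=CHPh)(H2IMes)(PCy3) (5 mol %), CH2Cl2, 40 °C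
Reagents that add atoms: 2-methyl-2-butene, CC=C(C)C
Why: Olefin cross-metathesis should turn both allyl groups into prenyl groups in one operation, the large excess of the partner alkene suppressing ring closure between the two allyl groups.

Step 12
Reactants: 16 2-{[(tert-butyldimethylsilyl)oxy]methyl}-3,5-bis(methoxymethoxy)-6-(3-methylbut-2-enyl)phenyl 4-methoxy-3-(methoxymethoxy)-2-(3-methylbut-2-enyl)benzoate
Product: 17 tert-butyl{[2-({1-[4-methoxy-3-(methoxymethoxy)-2-(3-methylbut-2-enyl)phenyl]vinyl}oxy)-4,6-bis(methoxymethoxy)-3-(3-methylbut-2-enyl)phenyl]methoxy}dimethylsilane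
Conditions: Cp2TiMe2 (3 equiv), toluene, 70 °C, dark; filtration through basic alumina
Reagents that add atoms: dimethyltitanocene, C[Ti](C)(C1C=CC=C1)C1C=CC=C1
Why: Petasis methylenation; the titanium methylidene formed on heating adds to the only carbonyl group present and the four-membered adduct collapses to the 1-arylvinyl aryl ether under non-acidic conditions that spare the silyl ether, the MOM ethers and the trisubstituted alkenes.

Step 13
Reactants: 17 tert-butyl{[2-({1-[4-methoxy-3-(methoxymethoxy)-2-(3-methylbut-2-enyl)phenyl]vinyl}oxy)-4,6-bis(methoxymethoxy)-3-(3-methylbut-2-enyl)phenyl]methoxy}dimethylsilane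
Product: 18 [2-({1-[4-methoxy-3-(methoxymethoxy)-2-(3-methylbut-2-enyl)phenyl]vinyl}oxy)-4,6-bis(methoxymethoxy)-3-(3-methylbut-2-enyl)phenyl]methanol
Conditions: Bu4NF, THF, 0 °C
Reagents that add atoms: none
Why: Fluoride desilylation is basic and so should leave the acid-labile enol ether and the MOM ethers untouched.

Step 14
Reactants: 18 [2-({1-[4-methoxy-3-(methoxymethoxy)-2-(3-methylbut-2-enyl)phenyl]vinyl}oxy)-4,6-bis(methoxymethoxy)-3-(3-methylbut-2-enyl)phenyl]methanol
Product: 19 2-({1-[4-methoxy-3-(methoxymethoxy)-2-(3-methylbut-2-enyl)phenyl]vinyl}oxy)-4,6-bis(methoxymethoxy)-3-(3-methylbut-2-enyl)benzaldehyde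
Conditions: MnO2 (activated, excess), CH2Cl2, rt
Reagents that add atoms: none
Why: MnO2 oxidation of an electron-rich benzylic alcohol is neutral and heterogeneous, so the enol ether should survive and the aldehyde cannot be over-oxidised.

Step 15
Reactants: 19 2-({1-[4-methoxy-3-(methoxymethoxy)-2-(3-methylbut-2-enyl)phenyl]vinyl}oxy)-4,6-bis(methoxymethoxy)-3-(3-methylbut-2-enyl)benzaldehyde
Product: 20 (2S)-2-[4-methoxy-3-(methoxymethoxy)-2-(3-methylbut-2-enyl)phenyl]-5,7-bis(methoxymethoxy)-8-(3-methylbut-2-enyl)chroman-4-one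
Conditions: [Rh(cod)Cl]2 (5 mol %), DTBM-SEGPHOS (10 mol %, its enantiomer chosen for (2S)-20), NaB[3,5-(CF3)2C6H3]4 (10 mol %), dry degassed 1,4-dioxane, 60 °C
Reagents that add atoms: none
Why: Proposed new method: oxidative addition of the formyl C–H bond of 19 to the cationic monovalent rhodium bisphosphine complex should give an acyl rhodium hydride, the enol ether alkene C2=C3 then coordinates, hydride is delivered to C2 and rhodium to the terminal C3, and C–C reductive elimination from the seven-membered acyl alkyl rhodacycle of trivalent rhodium forms C3–C4. The closest known reaction type is the rhodium-catalysed endo- and enantioselective hydroacylation of ortho-allylbenzaldehydes that carry 1,1-disubstituted alkenes, which gives 3-substituted tetralones; here the benzylic CH2 of that substrate class is replaced by the ether oxygen O1, a change not yet shown for an enol ether alkene. Ring C closes in the 6-endo-trig mode with respect to the alkene. The new stereocentre C2 is set in the hydride transfer step under catalyst control, the chiral bisphosphine selecting the alkene face that is bound to rhodium, and the substrate is achiral so that no matching problem arises. The step needs endo over exo regioselectivity, which is secured because the exo path would place rhodium on the fully substituted C2 and would have to build a quaternary carbon in a five-membered ring, and it needs C–C bond formation to outrun decarbonylation, which the two ortho substituents of the formyl group and the moderate temperature should slow. The two prenyl alkenes are trisubstituted and cannot reach the acyl rhodium centre in a ring of reasonable size, and the alkene C2=C3 has no allylic hydrogen, so it cannot isomerise.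

Step 16
Reactants: 20 (2S)-2-[4-methoxy-3-(methoxymethoxy)-2-(3-methylbut-2-enyl)phenyl]-5,7-bis(methoxymethoxy)-8-(3-methylbut-2-enyl)chroman-4-one
Product: 21 (2S)-5,7-dihydroxy-2-[3-hydroxy-4-methoxy-2-(3-methylbut-2-enyl)phenyl]-8-(3-methylbut-2-enyl)chroman-4-one
Conditions: HCl (1.25 M in MeOH), 40 °C
Reagents that add atoms: none
Why: Acid-catalysed acetal exchange with methanol removes the three MOM groups under conditions that should be too mild to add the new phenols across the prenyl double bonds and that, being acidic, avoid the base-induced retro-oxa-Michael opening of ring C that would racemise C2.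

**Compound list**

1 | 2,4,6-trihydroxybenzaldehyde | O=Cc1c(O)cc(O)cc1O | starting material
2 | 2-hydroxy-4,6-bis(methoxymethoxy)benzaldehyde | O=Cc1c(O)cc(OCOC)cc1OCOC | intermediate
3 | 2-(allyloxy)-4,6-bis(methoxymethoxy)benzaldehyde | O=Cc1c(OCC=C)cc(OCOC)cc1OCOC | intermediate
4 | [2-(allyloxy)-4,6-bis(methoxymethoxy)phenyl]methanol | OCc1c(OCC=C)cc(OCOC)cc1OCOC | intermediate
5 | tert-butyl{[2-(allyloxy)-4,6-bis(methoxymethoxy)phenyl]methoxy}dimethylsilane | CC(C)(C)[Si](C)(C)OCc1c(OCC=C)cc(OCOC)cc1OCOC | intermediate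
6 | 6-allyl-2-{[(tert-butyldimethylsilyl)oxy]methyl}-3,5-bis(methoxymethoxy)cyclohexa-2,4-dien-1-one (ortho-dienone, not isolated) | O=C1C(CC=C)C(OCOC)=CC(OCOC)=C1CO[Si](C)(C)C(C)(C)C | intermediate
7 | 2-allyl-6-{[(tert-butyldimethylsilyl)oxy]methyl}-3,5-bis(methoxymethoxy)phenol | CC(C)(C)[Si](C)(C)OCc1c(O)c(CC=C)c(OCOC)cc1OCOC | intermediate
8 | methyl 3-hydroxy-4-methoxybenzoate (methyl isovanillate) | COC(=O)c1ccc(OC)c(O)c1 | starting material
9 | methyl 3-(allyloxy)-4-methoxybenzoate | COC(=O)c1ccc(OC)c(OCC=C)c1 | intermediate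
10 | methyl 6-allyl-4-methoxy-5-oxocyclohexa-1,3-diene-1-carboxylate (ortho-dienone, not isolated) | COC(=O)C1=CC=C(OC)C(=O)C1CC=C | intermediate
11 | methyl 2-allyl-3-hydroxy-4-methoxybenzoate | COC(=O)c1ccc(OC)c(O)c1CC=C | intermediate
12 | methyl 2-allyl-4-methoxy-3-(methoxymethoxy)benzoate | COC(=O)c1ccc(OC)c(OCOC)c1CC=C | intermediate
13 | 2-allyl-4-methoxy-3-(methoxymethoxy)benzoic acid | OC(=O)c1ccc(OC)c(OCOC)c1CC=C | intermediate
14 | O-acylisourea of acid 13 with dicyclohexylcarbodiimide (not isolated) | C=CCc1c(C(=O)OC(=NC2CCCCC2)NC2CCCCC2)ccc(OC)c1OCOC | intermediate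
15 | 2-allyl-6-{[(tert-butyldimethylsilyl)oxy]methyl}-3,5-bis(methoxymethoxy)phenyl 2-allyl-4-methoxy-3-(methoxymethoxy)benzoate | CC(C)(C)[Si](C)(C)OCc1c(OC(=O)c2ccc(OC)c(OCOC)c2CC=C)c(CC=C)c(OCOC)cc1OCOC | intermediate
16 | 2-{[(tert-butyldimethylsilyl)oxy]methyl}-3,5-bis(methoxymethoxy)-6-(3-methylbut-2-enyl)phenyl 4-methoxy-3-(methoxymethoxy)-2-(3-methylbut-2-enyl)benzoate | CC(C)(C)[Si](C)(C)OCc1c(OC(=O)c2ccc(OC)c(OCOC)c2CC=C(C)C)c(CC=C(C)C)c(OCOC)cc1OCOC | intermediate
17 | tert-butyl{[2-({1-[4-methoxy-3-(methoxymethoxy)-2-(3-methylbut-2-enyl)phenyl]vinyl}oxy)-4,6-bis(methoxymethoxy)-3-(3-methylbut-2-enyl)phenyl]methoxy}dimethylsilane | CC(C)(C)[Si](C)(C)OCc1c(OC(=C)c2ccc(OC)c(OCOC)c2CC=C(C)C)c(CC=C(C)C)c(OCOC)cc1OCOC | intermediate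
18 | [2-({1-[4-methoxy-3-(methoxymethoxy)-2-(3-methylbut-2-enyl)phenyl]vinyl}oxy)-4,6-bis(methoxymethoxy)-3-(3-methylbut-2-enyl)phenyl]methanol | OCc1c(OC(=C)c2ccc(OC)c(OCOC)c2CC=C(C)C)c(CC=C(C)C)c(OCOC)cc1OCOC | intermediate
19 | 2-({1-[4-methoxy-3-(methoxymethoxy)-2-(3-methylbut-2-enyl)phenyl]vinyl}oxy)-4,6-bis(methoxymethoxy)-3-(3-methylbut-2-enyl)benzaldehyde | O=Cc1c(OC(=C)c2ccc(OC)c(OCOC)c2CC=C(C)C)c(CC=C(C)C)c(OCOC)cc1OCOC | intermediate
20 | (2S)-2-[4-methoxy-3-(methoxymethoxy)-2-(3-methylbut-2-enyl)phenyl]-5,7-bis(methoxymethoxy)-8-(3-methylbut-2-enyl)chroman-4-one | COc1ccc([C@@H]2CC(=O)c3c(OCOC)cc(OCOC)c(CC=C(C)C)c3O2)c(CC=C(C)C)c1OCOC | intermediate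
21 | (2S)-5,7-dihydroxy-2-[3-hydroxy-4-methoxy-2-(3-methylbut-2-enyl)phenyl]-8-(3-methylbut-2-enyl)chroman-4-one | COc1ccc([C@@H]2CC(=O)c3c(O)cc(O)c(CC=C(C)C)c3O2)c(CC=C(C)C)c1O | target

**Step count and risks**

Total steps: 16. Longest linear sequence: 12 steps (steps 1–5 and 10–16).

Most likely to fail:

1. Step 15 (proposed new method). Decarbonylation of the acyl rhodium hydride may outrun ring closure, hydride may be delivered with the wrong regiochemistry, or the facial selectivity at C2 may be poor.
 Fallback (known chemistry, same bond, sets out from 17 and comes back at 20): the enol ether of 17 would be hydroborated at its terminal carbon with 9-BBN (THF, rt) to give the alkylborane F1, which is oxidised in the same flask (H2O2, NaOH) to the racemic primary alcohol F2. Tosylation (TsCl, pyridine) would give the tosylate F3, buffered HF·pyridine would free the benzylic alcohol F4, and MnO2 would give the aldehyde tosylate F5. An N-heterocyclic carbene (2-mesityl-6,7-dihydro-5H-pyrrolo[2,1-c][1,2,4]triazol-2-ium chloride, DBU, dioxane, 60 °C) would then reverse the polarity of the formyl carbon, and the acyl anion equivalent would displace the tosylate at C3, a known route to chroman-4-ones, to give the racemic flavanone F6. Kinetic resolution by Noyori-type asymmetric transfer hydrogenation (RuCl(p-cymene)[(R,R)-TsDPEN], HCO2H/Et3N, EtOAc, rt, stopped near half conversion) should reduce the (2R) ketone to the cis-flavan-4-ol F7 and leave the (2S) ketone 20, which is separated by chromatography.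

2. Step 12. The ester carbonyl is shielded on both sides, so methylenation may stay incomplete, and the enol ether may hydrolyse during isolation.
 Fallback (forms the O1–C2 bond by C–O coupling instead; sets out from 13 and 7 and comes back at 17): acid 13 would be treated with MeLi (2.2 equiv, Et2O, 0 °C to rt; quench into aqueous NH4Cl) to give the methyl ketone F8. Enolisation and triflation (KN(SiMe3)2, PhNTf2, THF, −78 °C) would give the 1-arylvinyl triflate F9. Palladium-catalysed vinylation of phenol 7 (Pd2(dba)3, 2-(di-tert-butylphosphino)biphenyl, K3PO4, toluene, 80 °C) would give the bis-allyl enol ether F10. The double cross-metathesis of step 11 would then be run on F10 to reach 17.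

3. Step 5. At 190 °C the benzylic silyl ether may be lost or may migrate, and part of the material may rearrange by way of the blocked ortho carbon to the para position.
 Fallback (the rearrangement is moved to the aldehyde oxidation level, where the carbonyl group locks the new phenol by a hydrogen bond; sets out from 3 and comes back at 7): aldehyde 3 would be heated in PhNEt2 at 190 °C to give, by way of the ortho-dienone F11, the 3-allyl salicylaldehyde F12. NaBH4 would give the diol F13, an excess of TBSCl with imidazole the bis-silyl ether F14, and K2CO3 in MeOH would cleave only the aryl silyl ether to return 7.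

**Further compounds**

F1 | step 15 | B-alkyl-9-borabicyclo[3.3.1]nonane from hydroboration of 17 | CC(C)(C)[Si](C)(C)OCc1c(OC(CB2C3CCCC2CCC3)c2ccc(OC)c(OCOC)c2CC=C(C)C)c(CC=C(C)C)c(OCOC)cc1OCOC
F2 | step 15 | racemic 2-(2-{[(tert-butyldimethylsilyl)oxy]methyl}-3,5-bis(methoxymethoxy)-6-(3-methylbut-2-enyl)phenoxy)-2-[4-methoxy-3-(methoxymethoxy)-2-(3-methylbut-2-enyl)phenyl]ethanol | CC(C)(C)[Si](C)(C)OCc1c(OC(CO)c2ccc(OC)c(OCOC)c2CC=C(C)C)c(CC=C(C)C)c(OCOC)cc1OCOC
F3 | step 15 | p-toluenesulfonate of alcohol F2 | CC(C)(C)[Si](C)(C)OCc1c(OC(COS(=O)(=O)c2ccc(C)cc2)c2ccc(OC)c(OCOC)c2CC=C(C)C)c(CC=C(C)C)c(OCOC)cc1OCOC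
F4 | step 15 | benzylic alcohol from desilylation of F3 | OCc1c(OC(COS(=O)(=O)c2ccc(C)cc2)c2ccc(OC)c(OCOC)c2CC=C(C)C)c(CC=C(C)C)c(OCOC)cc1OCOC
F5 | step 15 | aldehyde tosylate from oxidation of F4 | O=Cc1c(OC(COS(=O)(=O)c2ccc(C)cc2)c2ccc(OC)c(OCOC)c2CC=C(C)C)c(CC=C(C)C)c(OCOC)cc1OCOC
F6 | step 15 | racemic 2-[4-methoxy-3-(methoxymethoxy)-2-(3-methylbut-2-enyl)phenyl]-5,7-bis(methoxymethoxy)-8-(3-methylbut-2-enyl)chroman-4-one | COc1ccc(C2CC(=O)c3c(OCOC)cc(OCOC)c(CC=C(C)C)c3O2)c(CC=C(C)C)c1OCOC
F7 | step 15 | (2R,4R)-2-[4-methoxy-3-(methoxymethoxy)-2-(3-methylbut-2-enyl)phenyl]-5,7-bis(methoxymethoxy)-8-(3-methylbut-2-enyl)chroman-4-ol | COc1ccc([C@H]2C[C@@H](O)c3c(OCOC)cc(OCOC)c(CC=C(C)C)c3O2)c(CC=C(C)C)c1OCOC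
F8 | step 12 | 1-[2-allyl-4-methoxy-3-(methoxymethoxy)phenyl]ethanone | CC(=O)c1ccc(OC)c(OCOC)c1CC=C
F9 | step 12 | 1-[2-allyl-4-methoxy-3-(methoxymethoxy)phenyl]vinyl trifluoromethanesulfonate | C=C(OS(=O)(=O)C(F)(F)F)c1ccc(OC)c(OCOC)c1CC=C
F10 | step 12 | tert-butyl{[3-allyl-2-({1-[2-allyl-4-methoxy-3-(methoxymethoxy)phenyl]vinyl}oxy)-4,6-bis(methoxymethoxy)phenyl]methoxy}dimethylsilane | CC(C)(C)[Si](C)(C)OCc1c(OC(=C)c2ccc(OC)c(OCOC)c2CC=C)c(CC=C)c(OCOC)cc1OCOC
F11 | step 5 | 5-allyl-2,4-bis(methoxymethoxy)-6-oxocyclohexa-1,3-diene-1-carbaldehyde (ortho-dienone) | O=CC1=C(OCOC)C=C(OCOC)C(CC=C)C1=O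
F12 | step 5 | 3-allyl-2-hydroxy-4,6-bis(methoxymethoxy)benzaldehyde | O=Cc1c(O)c(CC=C)c(OCOC)cc1OCOC
F13 | step 5 | 2-allyl-6-(hydroxymethyl)-3,5-bis(methoxymethoxy)phenol | OCc1c(O)c(CC=C)c(OCOC)cc1OCOC
F14 | step 5 | bis(tert-butyldimethylsilyl) ether of diol F13 | CC(C)(C)[Si](C)(C)OCc1c(O[Si](C)(C)C(C)(C)C)c(CC=C)c(OCOC)cc1OCOC
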